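**Retrosynthetic overview**

1. Target 15 is a depside: ring B is methyl orsellinate, acylated on its 4-oxygen by ring A, a hexasubstituted benzoyl unit (C1 carbonyl, C2 OH, C3 CH3, C4 OH, C5 Cl, C6 CH3).
2. The strategy rests on reading ring A as alkyne plus diene: the C1–C6 edge (ester carbon on C1, methyl on C6) is a but-2-ynoate, and C2–C5 (O, CH3, O, Cl) is the bis-silyl dienol ether of a 4-chloro-2-methylacetoacetate. Cutting C1–C2 and C5–C6 gives ynoate 4 and chlorodiene 12.
3. The depside C–O bond is therefore made first, on unhindered but-2-ynoic acid (1 + 2 → 3, then 2-O-silylation → 4), before C1 carries its two ortho substituents.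
4. Diene 12 comes from methyl propanoate 5 and the chloroacetyl Weinreb amide 6 (Claisen-type acylation to 9), followed by two successive enol silylations.
5. Ring order: ring B is purchased; ring A is the only ring formed (step 6, [4+2] then aromatisation); a final desilylation releases 15.

Key step: step 6

Remark on the chemistry: the target has no stereocentre. Compound 9 is racemic, 8 and 13 are diastereomer mixtures and 10 is expected as an E/Z mixture about C2=C3. Their SMILES carry no descriptor at these positions, because each element is erased in the operation that follows. The β-keto ester 9 is assembled by acylation rather than by C-methylation of a 4-chloroacetoacetate, whose enolate is prone to self-alkylation at the chloromethyl ketone.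

**Route**

Step 1
Reactants: 1 methyl orsellinate (methyl 2,4-dihydroxy-6-methylbenzoate); 2 but-2-ynoic acid
Product: 3 methyl 4-(but-2-ynoyloxy)-2-hydroxy-6-methylbenzoate
Conditions: DCC, DMAP (5 mol %), CH2Cl2, 0 °C
Reagents that add atoms: none
Why: Steglich esterification, expected at O4 because the 4-hydroxyl is the free, more acidic and unhindered phenol whereas the 2-hydroxyl is tied up in a hydrogen bond to the ester carbonyl; low temperature and only catalytic DMAP limit conjugate addition to the ynoate.

Step 2
Reactants: 3 methyl 4-(but-2-ynoyloxy)-2-hydroxy-6-methylbenzoate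
Product: 4 methyl 4-(but-2-ynoyloxy)-2-(tert-butyldimethylsilyloxy)-6-methylbenzoate
Conditions: TBSOTf, 2,6-lutidine, CH2Cl2, 0 °C
Reagents that add atoms: tert-butyldimethylsilyl trifluoromethanesulfonate (TBSOTf), CC(C)(C)[Si](C)(C)OS(=O)(=O)C(F)(F)F
Why: O-silylation of a chelated phenol by a silyl triflate and a hindered, non-nucleophilic base, which leaves the aryl ynoate untouched and masks the one acidic hydrogen that would otherwise protodesilylate the ketene acetal diene in step 6.

Step 3
Reactants: 5 methyl propanoate; 6 2-chloro-N-methoxy-N-methylacetamide
Product: 9 racemic methyl 4-chloro-2-methyl-3-oxobutanoate, via lithium enolate of methyl propanoate 7 (not isolated), via chelated lithium carbinolamine adduct 8 (not isolated)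
Conditions: LiN(i-Pr)2, THF, −78 °C; then 6, −78 °C; then 1 M HCl, −78 to 0 °C
Reagents that add atoms: none
Why: Crossed Claisen-type acylation of an ester enolate by a Weinreb amide, in which the chelated tetrahedral adduct 8 survives until the acid quench, so that the acidic β-keto ester never meets the enolate and carbonyl addition at −78 °C outruns displacement of the primary chloride; the C2 stereocentre is formed racemic and becomes sp2 in the next step.

Step 4
Reactants: 9 racemic methyl 4-chloro-2-methyl-3-oxobutanoate
Product: 10 methyl 4-chloro-2-methyl-3-(trimethylsilyloxy)but-2-enoate (E/Z mixture)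
Conditions: TMSCl, Et3N, toluene, rt
Reagents that add atoms: chlorotrimethylsilane, C[Si](C)(C)Cl
Why: Amine-mediated O-silylation of the β-keto ester enol, which places the double bond at C2=C3 because only that enol is conjugated to the ester, while the hindered amine at room temperature is a poor nucleophile toward the chloromethyl group.

Step 5
Reactants: 10 methyl 4-chloro-2-methyl-3-(trimethylsilyloxy)but-2-enoate
Product: 12 (1E,3Z)-4-chloro-1-methoxy-2-methyl-1,3-bis(trimethylsilyloxy)buta-1,3-diene, via chlorinated lithium dienolate 11 (not isolated)
Conditions: LiN(i-Pr)2, THF, −78 °C; then TMSCl, −78 to 0 °C; hexane, filtration under argon, used crude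
Reagents that add atoms: chlorotrimethylsilane, C[Si](C)(C)Cl
Why: γ-Deprotonation of a 3-silyloxy-2-enoate and O-silylation of the dienolate, the standard entry to 1-alkoxy-1,3-bis(silyloxy)dienes, here helped by the chlorine that acidifies the γ-hydrogens; chlorine is expected cis to the 3-silyloxy group (3Z) because the other geometry suffers allylic 1,3-strain against the C2 methyl.

Step 6
Reactants: 4 methyl 4-(but-2-ynoyloxy)-2-(tert-butyldimethylsilyloxy)-6-methylbenzoate; 12 (1E,3Z)-4-chloro-1-methoxy-2-methyl-1,3-bis(trimethylsilyloxy)buta-1,3-diene
Product: 14 methyl 2-(tert-butyldimethylsilyloxy)-4-[(5-chloro-2,4-dihydroxy-3,6-dimethylbenzoyl)oxy]-6-methylbenzoate, via cyclohexa-1,4-diene cycloadduct 13 (not isolated)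
Conditions: 12 (2.5 equiv), toluene, 120 °C, sealed tube; then 1 M HCl, THF, 0 °C to rt
Reagents that add atoms: none
Why: A normal-demand, strongly asynchronous [4+2] cycloaddition is expected, in which the CHCl terminus of 12 (the vinylogous nucleophilic end of the ketene acetal) bonds to the methyl-bearing β-carbon of ynoate 4 (future C5–C6) and the ketene-acetal carbon then bonds to the ynoate α-carbon (future C1–C2), giving cyclohexa-1,4-diene 13. The closest known reaction type is the Diels–Alder benzannulation of 1-alkoxy-1,3-bis(silyloxy)buta-1,3-dienes with alkynoates to give resorcylates, of which this fully substituted chlorodiene with an internal alkyne is a hindered case that calls for heat and excess diene. Ring A is closed as a six-membered carbocycle by this intermolecular two-bond union; on acid work-up the C2 mixed ketal collapses with loss of methanol, the C5 hydrogen is shed in the dienone-to-phenol tautomerisation and both trimethylsilyl ethers are hydrolysed, so the two oxygens and the chlorine all stay on the arene. No stereocentre persists, since the two sp3 carbons of 13 (C2 and C5) become aromatic. The selectivity needed is regiochemical and is secured by the polarity match just described together with the (3Z) geometry, which holds chlorine on the outside of the s-cis diene so that the reactive conformation is accessible. The aryl tert-butyldimethylsilyl ether, the methyl ester and the new aryl ester should tolerate both the heating and the brief exposure to dilute acid.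

Step 7
Reactants: 14 methyl 2-(tert-butyldimethylsilyloxy)-4-[(5-chloro-2,4-dihydroxy-3,6-dimethylbenzoyl)oxy]-6-methylbenzoate
Product: 15 methyl 4-[(5-chloro-2,4-dihydroxy-3,6-dimethylbenzoyl)oxy]-2-hydroxy-6-methylbenzoate (the target)
Conditions: HF·pyridine, pyridine, THF, 0 °C to rt
Reagents that add atoms: none
Why: Fluoride-driven desilylation of an aryl silyl ether under pyridine-buffered, non-basic conditions, in which Si–F bond formation cleaves the Si–O bond while the depside ester, the methyl ester and the aryl chloride meet no basic nucleophile.

**Compound list**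

1 | methyl orsellinate (methyl 2,4-dihydroxy-6-methylbenzoate) | COC(=O)c1c(C)cc(O)cc1O | starting material
2 | but-2-ynoic acid | CC#CC(=O)O | starting material
3 | methyl 4-(but-2-ynoyloxy)-2-hydroxy-6-methylbenzoate | CC#CC(=O)Oc1cc(C)c(C(=O)OC)c(O)c1 | intermediate
4 | methyl 4-(but-2-ynoyloxy)-2-(tert-butyldimethylsilyloxy)-6-methylbenzoate | CC#CC(=O)Oc1cc(C)c(C(=O)OC)c(O[Si](C)(C)C(C)(C)C)c1 | intermediate
5 | methyl propanoate | CCC(=O)OC | starting material
6 | 2-chloro-N-methoxy-N-methylacetamide | CON(C)C(=O)CCl | starting material
7 | lithium enolate of methyl propanoate, methyl cis to methoxy (not isolated) | C/C=C(\OC)O[Li] | intermediate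
8 | lithium 1-chloro-4-methoxy-2-[methoxy(methyl)amino]-3-methyl-4-oxobutan-2-olate, the chelated carbinolamine adduct (diastereomer mixture, not isolated) | COC(=O)C(C)C(CCl)(O[Li])N(C)OC | intermediate
9 | racemic methyl 4-chloro-2-methyl-3-oxobutanoate | COC(=O)C(C)C(=O)CCl | intermediate
10 | methyl 4-chloro-2-methyl-3-(trimethylsilyloxy)but-2-enoate (E/Z mixture about C2=C3) | COC(=O)C(C)=C(CCl)O[Si](C)(C)C | intermediate
11 | lithium dienolate of 10, drawn in the geometry that leads to 12 (not isolated) | CO/C(O[Li])=C(/C)\C(O[Si](C)(C)C)=C\Cl | intermediate
12 | (1E,3Z)-4-chloro-1-methoxy-2-methyl-1,3-bis(trimethylsilyloxy)buta-1,3-diene | CO/C(O[Si](C)(C)C)=C(/C)\C(O[Si](C)(C)C)=C\Cl | intermediate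
13 | cyclohexa-1,4-diene cycloadduct: 3-(tert-butyldimethylsilyloxy)-4-(methoxycarbonyl)-5-methylphenyl 3-chloro-6-methoxy-2,5-dimethyl-4,6-bis(trimethylsilyloxy)cyclohexa-1,4-diene-1-carboxylate (diastereomer mixture, not isolated) | COC1(O[Si](C)(C)C)C(C)=C(O[Si](C)(C)C)C(Cl)C(C)=C1C(=O)Oc1cc(C)c(C(=O)OC)c(O[Si](C)(C)C(C)(C)C)c1 | intermediate
14 | methyl 2-(tert-butyldimethylsilyloxy)-4-[(5-chloro-2,4-dihydroxy-3,6-dimethylbenzoyl)oxy]-6-methylbenzoate | COC(=O)c1c(C)cc(OC(=O)c2c(C)c(Cl)c(O)c(C)c2O)cc1O[Si](C)(C)C(C)(C)C | intermediate
15 | methyl 4-[(5-chloro-2,4-dihydroxy-3,6-dimethylbenzoyl)oxy]-2-hydroxy-6-methylbenzoate | COC(=O)c1c(C)cc(OC(=O)c2c(C)c(Cl)c(O)c(C)c2O)cc1O | target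

**Step count**

Total: 7 steps. Longest linear sequence: 5 steps (steps 3, 4, 5, 6, 7 from methyl propanoate); the ring B branch is 4 steps (1, 2, 6, 7).

**Steps most likely to fail**

Step 6. The cycloaddition may be outpaced by thermal decay of the diene (silyl transfer, hydrolysis by adventitious moisture), because chlorine on the reacting terminus and the fully substituted diene backbone slow bond formation to an internal, singly activated alkyne. In addition, the C2 mixed ketal of the adduct may lose silanol in place of methanol, which would leave a methyl ether on ring A. The fallback sets out from 4, runs the same benzannulation with the chlorine-free, more nucleophilic diene and puts the chlorine on afterwards. Purchased methyl 2-methyl-3-oxobutanoate (COC(=O)C(C)C(C)=O) is silylated (TMSCl, Et3N) to methyl 2-methyl-3-(trimethylsilyloxy)but-2-enoate F1. LiN(i-Pr)2 and then TMSCl convert this into (E)-1-methoxy-2-methyl-1,3-bis(trimethylsilyloxy)buta-1,3-diene F2. Heating F2 with 4 should give the chlorine-free cyclohexa-1,4-diene cycloadduct F3, which dilute acid aromatises to methyl 2-(tert-butyldimethylsilyloxy)-4-[(2,4-dihydroxy-3,6-dimethylbenzoyl)oxy]-6-methylbenzoate F4. Electrophilic chlorination of F4 with N-chlorosuccinimide (1 equiv, MeCN, 0 °C) is expected at ring A C5, the only free position of that ring and ortho and para to its two free hydroxyls, whereas ring B carries only an acyloxy and a silyloxy donor. This returns to the route at 14.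

Step 5. Deprotonation next to chlorine by a lithium amide may be followed by loss of chloride from the dienolate or by attack of the amide on the silyl enol ether, and the hydrolytically fragile diene may be lost on isolation. The fallback sets out from 9 and makes 12 in one flask by soft enolisation with TMSOTf (2.3 equiv) and Et3N (2.5 equiv) in Et2O at 0 °C. Both enol silylations then run through silylated carbonyl species deprotonated by the amine, so no lithium dienolate is formed; the ammonium triflate separates as a second phase and the ether layer is concentrated and used directly. Compound 10 forms in the flask on the way, and no compound outside the list arises (F0). The route is rejoined at 12.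

Step 3. Proton transfer from the α-chloro amide to the ester enolate, displacement of the primary chloride, or self-condensation of methyl propanoate may compete with acylation. The fallback sets out from 5 and traps its enolate as the ketene silyl acetal (E)-1-methoxy-1-(trimethylsilyloxy)prop-1-ene F5 (LiN(i-Pr)2, THF, −78 °C; then TMSCl). This neutral nucleophile is C-acylated with chloroacetyl chloride (ClCC(=O)Cl; CH2Cl2, 0 °C to rt, ZnCl2 cat. if needed), a known acylation of ketene silyl acetals by acid chlorides. Loss of the silyl group as its chloride gives 9 directly, where the route is rejoined.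

**Further compounds**

F1 | step 6 | methyl 2-methyl-3-(trimethylsilyloxy)but-2-enoate (E/Z mixture) | COC(=O)C(C)=C(C)O[Si](C)(C)C
F2 | step 6 | (E)-1-methoxy-2-methyl-1,3-bis(trimethylsilyloxy)buta-1,3-diene | CO/C(O[Si](C)(C)C)=C(/C)C(=C)O[Si](C)(C)C
F3 | step 6 | chlorine-free cyclohexa-1,4-diene cycloadduct of 4 and F2 (not isolated) | COC1(O[Si](C)(C)C)C(C)=C(O[Si](C)(C)C)CC(C)=C1C(=O)Oc1cc(C)c(C(=O)OC)c(O[Si](C)(C)C(C)(C)C)c1
F4 | step 6 | methyl 2-(tert-butyldimethylsilyloxy)-4-[(2,4-dihydroxy-3,6-dimethylbenzoyl)oxy]-6-methylbenzoate | COC(=O)c1c(C)cc(OC(=O)c2c(C)cc(O)c(C)c2O)cc1O[Si](C)(C)C(C)(C)C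
F0 | step 5 | none | none
F5 | step 3 | (E)-1-methoxy-1-(trimethylsilyloxy)prop-1-ene | C/C=C(\OC)O[Si](C)(C)C
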